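## Structural features

The target is a flavone: a benzo ring A fused along C4a–C8a to a γ-pyranone ring C (O1, C2, C3, C4=O), with a 3,4,5-trimethoxyphenyl ring B joined to C2 by the single C2–C1' bond. Ring A carries a hydroxyl on C5, a hydroxyl on C7, a methoxy group on C8 and the ring oxygen on C8a, so C6–H is its only hydrogen. The molecule is achiral and has no stereocentre, so no relative configuration has to be set and nothing can epimerise. The fragile points are three. The C2–C3 enone of ring C is open to conjugate addition, hydroxide ring opening and hydrogenation. The 5-hydroxy/8-methoxy pair is a para-methoxyphenol that an oxidant can take to a flavone-5,8-quinone. Strong acid can isomerise the 8-methoxy pattern to the 6-methoxy one by ring opening and reclosure. The real difficulty is regiochemical: O7 (free), O8 (methylated) and O1 (in the ring) are contiguous and must be told apart, and the isolated C5 oxygen must be placed without drifting into the 6-methoxy series. The key step uses the fact that C5–H is the one ring A C–H bond attached to C4a, next to the C4 carbonyl oxygen, so that O4, C4, C4a and C5 can hold a metal in a five-membered chelate. The O7/O8/O1 triad then maps directly onto the three adjacent hydroxyls of a pyrogallol ketone, whose different acidities separate O7 from O8.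

## Logic of the disconnections

13 is first traced back to 12 by placing an acetyl group on O7; the bond cut is the ester C–O bond. The skeleton is not simplified, but 12 is what the oxidation delivers, and an acyl group on O7 is wanted during that oxidation. The forward step must be a transesterification mild enough to spare the chromone, the four methyl ethers and the chelated 5-hydroxyl.

12 is cut at the C5–O bond, through 11, to give 10. This removes the isolated oxygen and turns a 5,7,8-trioxygenated ring A, hard to secure from phloroglucinol precursors, into a 7,8-dioxygenated one. The forward step must oxidise one aromatic C–H bond out of five and stop at the phenol oxidation level.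

10 is related to 8, through 9, by exchanging the O7 acetyl for a benzyl group. The reason is compatibility: the base-mediated C–C bond formation and the cyclisation cannot carry an aryl ester, and the oxidation cannot carry an electron-rich benzyl ether. The forward step must cleave the O–CH2 bond without saturating C2–C3.

8 is cut at O1–C2, which opens ring C to the 1,3-diketone 7. The heterocycle is reduced to an open chain on a phenol. The forward cyclodehydration must be acidic enough to lose water but must keep the benzyl ether.

7 is cut at the C–C bond between its methylene carbon and the aroyl carbonyl (the future C3–C2 bond), through 6, to give 4 and 5. This is the most convergent cut and splits the molecule into a ring A half and a ring B half. The forward step must acylate the enolate on carbon in the presence of a phenol.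

4 is cut at the O–CH3 bond on the middle oxygen to give 3. The forward step must methylate one of two hydroxyls, the one that is not hydrogen-bonded to the ketone.

3 is cut at the O–CH2Ph bond to give 1 and 2. The forward step must alkylate one of three hydroxyls, the most acidic one, para to the acetyl group.

## Other disconnections considered

Alternative 1: Ring C is cut at three bonds at once (C4a–C4, C4–C3 and O1–C2). This returns the ortho-iodophenol A1 (3,5-bis(benzyloxy)-2-iodo-6-methoxyphenol), the arylacetylene A2 (5-ethynyl-1,2,3-trimethoxybenzene) and carbon monoxide A3.
- Forward key step: zerovalent palladium would insert into the C–I bond of A1, take up A3 to an aroylpalladium species and couple it with A2 to an ortho-hydroxyaryl ynone. The phenol would then close ring C by 6-endo-dig conjugate addition to the bis-benzyl flavone A4, and double hydrogenolysis would give 13.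
- In favour: it is the most convergent plan. All ring A oxygens are in place before the key step and no oxidant meets the electron-rich rings, so on chemoselectivity of the key step it is better than the chosen plan.
- Against: the regiochemical problem is moved into A1, not solved. A1 is a pentasubstituted benzene in which three phenolic oxygens must be differentiated and iodine placed between two oxygens. Oxidative addition into so electron-rich and doubly ortho-substituted an iodide should be slow. 5-exo closure to an aurone competes with the 6-endo mode. A toxic gas is handled under pressure.
- Comparison: structurally, the chosen plan inherits the O7/O8/O1 pattern from 1 at no cost, whereas A1 would probably need five or six steps, so the total would not fall below seven. Mechanistically both key steps are catalytic and both plans end with one mild deprotection; on those points they are equal.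

Alternative 2: Ring A is built, not bought. The C4a–C5 bond is cut (and C8–C8a one stage earlier), leading back to the cyclobutenone A5 (racemic 4-hydroxy-3-isopropoxy-4-[4-oxo-6-(3,4,5-trimethoxyphenyl)-4H-pyran-2-yl]cyclobut-2-en-1-one). A5 is the adduct of a C-metallated 2-aryl-4-pyranone and a squaric acid monoester.
- Forward key step: on heating, A5 would open by 4π-electrocyclic ring opening to a dienylketene. The ketene carbon would bond to pyranone C3 in a 6π-electrocyclisation, and tautomerisation would give the hydroquinone A6 (5,8-dihydroxy-7-isopropoxy-2-(3,4,5-trimethoxyphenyl)-4H-chromen-4-one). Methylation at O8 (the 5-hydroxyl being chelated) and removal of the isopropyl group would then give 13.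
- In favour: every substituent position of ring A is dictated by the connectivity of the four-membered ring, so regiochemistry is as unambiguous as in the chosen plan (equal). The key step needs only heat, no metal and no oxidant, and is better on that ground.
- Against: A6 is a free para-hydroquinone and should be more prone to oxidation to the quinone than anything in the chosen route, where the same para relationship stays masked as an ester until the oxidant is destroyed. The metallated pyranone carries its own electrophilic enone and must add to only one of the two squarate carbonyls. Two further operations follow the key step, one of which must cleave a secondary alkyl ether in the presence of four methyl ethers.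
- Comparison: the pyranone and squarate building blocks plus addition, thermolysis, methylation and dealkylation add up to clearly more than seven steps.

Alternative 3: The C2–C1' bond is cut, giving the ring B-free chromone A7 (7-(benzyloxy)-5-hydroxy-8-methoxy-4H-chromen-4-one) and the boronic acid A8 ((3,4,5-trimethoxyphenyl)boronic acid).
- Forward key step: A8 would transmetallate to divalent palladium. The arylpalladium species would add across C2–C3 of A7 with the aryl group going to C2, the β-carbon of the enone. β-Hydride elimination, with re-oxidation of palladium by a terminal oxidant, would give A9 (7-(benzyloxy)-5-hydroxy-8-methoxy-2-(3,4,5-trimethoxyphenyl)-4H-chromen-4-one). Hydrogenolysis of the benzyl ether would give 13.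
- In favour: ring B arrives last, so for analogue work this plan is better than the chosen one. The 5-hydroxyl is present from the start. Like the chosen plan it functionalises a C–H bond catalytically at a late stage and ends with one mild deprotection (equal).
- Against: A7 is no easier to make than 10. A 5,7-dioxygenated 8-methoxychromone comes from a phloroglucinol ketone whose two ortho hydroxyls differ, so ring closure can give the 8-methoxy or the 6-methoxy series, the ambiguity that 1 avoids. If re-oxidation lags, the reaction stops at the flavanone. The electron-rich A8 is prone to protodeboronation. The oxidant meets a free 5-hydroxy-8-methoxy ring.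
- Comparison: two steps follow A7, but A7 needs about as many steps as 10, so there is no gain in step economy.

Key step: step 6

Remark on the chemistry: when the C4 carbonyl oxygen holds ruthenium at C5, the chelate contains Ru, O, C4, C4a and C5 and is therefore five-membered, not six-membered; the route is argued on that basis. Compounds 1, 2 and 5 are taken as commercial.

## Steps

Step 1
Reactants: 1 2',3',4'-trihydroxyacetophenone (gallacetophenone); 2 benzyl bromide
Product: 3 1-[4-(benzyloxy)-2,3-dihydroxyphenyl]ethan-1-one
Conditions: BnBr (1.0 equiv), NaHCO3 (1.2 equiv), DMF, 40 °C
Reagents that add atoms: none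
Why: Williamson etherification; the 4-hydroxyl, para to the acetyl group, is the most acidic and the only one that hydrogencarbonate deprotonates to a useful extent, while the 2-hydroxyl is locked in a hydrogen bond to the ketone and the 3-hydroxyl is less acidic; one equivalent of halide limits a second alkylation.

Step 2
Reactants: 3 1-[4-(benzyloxy)-2,3-dihydroxyphenyl]ethan-1-one
Product: 4 1-[4-(benzyloxy)-2-hydroxy-3-methoxyphenyl]ethan-1-one
Conditions: MeI (1.1 equiv), K2CO3 (1.1 equiv), acetone, reflux
Reagents that add atoms: iodomethane, CI
Why: Williamson etherification; the 2-hydroxyl is tied to the ketone by a strong hydrogen bond and its oxygen is a poor nucleophile, so methylation should fall on O3, as is usual for 2,3-dihydroxyaryl ketones.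

Step 3
Reactants: 4 1-[4-(benzyloxy)-2-hydroxy-3-methoxyphenyl]ethan-1-one; 5 3,4,5-trimethoxybenzoyl chloride
Product: 7 1-[4-(benzyloxy)-2-hydroxy-3-methoxyphenyl]-3-(3,4,5-trimethoxyphenyl)propane-1,3-dione, via dilithium enolate-phenolate 6 (not isolated)
Conditions: LiN(SiMe3)2 (3.3 equiv), THF, −78 → −10 °C; then 5, −78 °C → rt; 1 M HCl
Reagents that add atoms: none
Why: Claisen-type C-aroylation of a ketone enolate, the one-flask form of the Baker–Venkataraman sequence; two equivalents of amide form the phenolate and the enolate, the third takes up the acidic proton of the diketone and so prevents a second acylation; any O-aroylated phenolate would rearrange to the same diketone under the excess base.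

Step 4
Reactants: 7 1-[4-(benzyloxy)-2-hydroxy-3-methoxyphenyl]-3-(3,4,5-trimethoxyphenyl)propane-1,3-dione
Product: 8 7-(benzyloxy)-8-methoxy-2-(3,4,5-trimethoxyphenyl)-4H-chromen-4-one
Conditions: NaOAc, AcOH, reflux
Reagents that add atoms: none
Why: Cyclodehydration of an ortho-hydroxyaryl 1,3-diketone; the phenol adds to the aroyl carbonyl to form the O1–C2 bond and loss of water gives the pyranone; the acetate-buffered acid is mild enough to keep the benzyl ether and the methyl ethers.

Step 5
Reactants: 8 7-(benzyloxy)-8-methoxy-2-(3,4,5-trimethoxyphenyl)-4H-chromen-4-one
Product: 10 8-methoxy-4-oxo-2-(3,4,5-trimethoxyphenyl)-4H-chromen-7-yl acetate, via 7-hydroxyflavone 9 (not isolated)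
Conditions: H2 (1 atm), 10% Pd/C, THF, rt; N2 purge; then Ac2O, Et3N, DMAP (cat.), rt
Reagents that add atoms: acetic anhydride, CC(=O)OC(C)=O
Why: Hydrogenolysis of a benzyl aryl ether should be faster than reduction of the cross-conjugated C2–C3 bond at one atmosphere; the acidic 7-hydroxyl is then acetylated in the same flask by nucleophilic catalysis, which avoids isolating a poorly soluble phenol.

Step 6
Reactants: 10 8-methoxy-4-oxo-2-(3,4,5-trimethoxyphenyl)-4H-chromen-7-yl acetate
Product: 12 5-hydroxy-8-methoxy-4-oxo-2-(3,4,5-trimethoxyphenyl)-4H-chromen-7-yl acetate, via C5 trifluoroacetate 11 (not isolated)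
Conditions: [RuCl2(p-cymene)]2 (5 mol%), PhI(OCOCF3)2 (2 equiv), CF3CO2H/(CF3CO)2O, 80 °C; evaporate; EtOAc, cold aq. Na2SO3, then aq. NaHCO3
Reagents that add atoms: [bis(trifluoroacetoxy)iodo]benzene, O=C(OI(OC(=O)C(F)(F)F)c1ccccc1)C(F)(F)F
Why: Chloride–trifluoroacetate exchange in the acidic medium should give an electrophilic divalent ruthenium trifluoroacetate that binds the C4 carbonyl oxygen of 10; carboxylate-assisted cleavage of the adjacent C5–H bond then gives a five-membered ruthenacycle (Ru, O, C4, C4a, C5). PhI(OCOCF3)2 oxidises this metallacycle to a tetravalent ruthenium trifluoroacetate, and C–O reductive elimination releases the aryl trifluoroacetate 11 and returns divalent ruthenium. The closest known reaction type is the ruthenium-catalysed, ketone-directed ortho C–H hydroxylation of aryl ketones, which is established for C5 of chromones and flavones. No ring is closed and no stereocentre is formed; one C–O bond is made. The selectivity needed is C5 over C6, C3 and the C2'/C6' positions of ring B: only C5–H fits a five-membered chelate (C3 would need a four-membered one, C6 and ring B are out of reach), and C5 is also para to the 8-methoxy group, which helps electrophilic metalation. Over-oxidation should be held back because the new oxygen stays acylated as 11 in the anhydrous medium, the 7-acetate and the acid-complexed chromone keep rings A and B electron-poor, and excess trivalent iodine is reduced by sulfite before hydrogencarbonate hydrolyses the trifluoroacetate. The 7-acetate should survive the short cold wash, and any exchange of it for trifluoroacetate in the hot medium would only anticipate step 7.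

Step 7
Reactants: 12 5-hydroxy-8-methoxy-4-oxo-2-(3,4,5-trimethoxyphenyl)-4H-chromen-7-yl acetate
Product: 13 5,7-dihydroxy-8-methoxy-2-(3,4,5-trimethoxyphenyl)-4H-chromen-4-one (3',4',5'-trimethoxywogonin)
Conditions: K2CO3 (1.5 equiv), MeOH, 0 °C → rt, under N2; then 1 M HCl to pH 5
Reagents that add atoms: none
Why: Base-mediated transesterification of an activated aryl acetate to methyl acetate; at room temperature carbonate in methanol should not open the chromone or touch the methyl ethers, and the chelated 5-hydroxyl is inert.

## Compound list

1 | 2',3',4'-trihydroxyacetophenone (gallacetophenone) | CC(=O)c1ccc(O)c(O)c1O | starting material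
2 | benzyl bromide | BrCc1ccccc1 | starting material
3 | 1-[4-(benzyloxy)-2,3-dihydroxyphenyl]ethan-1-one | CC(=O)c1ccc(OCc2ccccc2)c(O)c1O | intermediate
4 | 1-[4-(benzyloxy)-2-hydroxy-3-methoxyphenyl]ethan-1-one | CC(=O)c1ccc(OCc2ccccc2)c(OC)c1O | intermediate
5 | 3,4,5-trimethoxybenzoyl chloride | COc1cc(C(Cl)=O)cc(OC)c1OC | starting material
6 | dilithium 3-(benzyloxy)-2-methoxy-6-(1-oxidoethenyl)phenolate (enolate-phenolate of 4) | [Li+].[Li+].C=C([O-])c1ccc(OCc2ccccc2)c(OC)c1[O-] | intermediate (not isolated)
7 | 1-[4-(benzyloxy)-2-hydroxy-3-methoxyphenyl]-3-(3,4,5-trimethoxyphenyl)propane-1,3-dione | COc1cc(C(=O)CC(=O)c2ccc(OCc3ccccc3)c(OC)c2O)cc(OC)c1OC | intermediate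
8 | 7-(benzyloxy)-8-methoxy-2-(3,4,5-trimethoxyphenyl)-4H-chromen-4-one | COc1cc(-c2cc(=O)c3ccc(OCc4ccccc4)c(OC)c3o2)cc(OC)c1OC | intermediate
9 | 7-hydroxy-8-methoxy-2-(3,4,5-trimethoxyphenyl)-4H-chromen-4-one | COc1cc(-c2cc(=O)c3ccc(O)c(OC)c3o2)cc(OC)c1OC | intermediate (not isolated)
10 | 8-methoxy-4-oxo-2-(3,4,5-trimethoxyphenyl)-4H-chromen-7-yl acetate | COc1cc(-c2cc(=O)c3ccc(OC(C)=O)c(OC)c3o2)cc(OC)c1OC | intermediate
11 | 7-acetoxy-8-methoxy-4-oxo-2-(3,4,5-trimethoxyphenyl)-4H-chromen-5-yl trifluoroacetate | COc1cc(-c2cc(=O)c3c(OC(=O)C(F)(F)F)cc(OC(C)=O)c(OC)c3o2)cc(OC)c1OC | intermediate (not isolated)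
12 | 5-hydroxy-8-methoxy-4-oxo-2-(3,4,5-trimethoxyphenyl)-4H-chromen-7-yl acetate | COc1cc(-c2cc(=O)c3c(O)cc(OC(C)=O)c(OC)c3o2)cc(OC)c1OC | intermediate
13 | 5,7-dihydroxy-8-methoxy-2-(3,4,5-trimethoxyphenyl)-4H-chromen-4-one | COc1cc(-c2cc(=O)c3c(O)cc(O)c(OC)c3o2)cc(OC)c1OC | target

## Step count and risk assessment

Total step count: 7. Longest linear sequence: 7 steps (1 → 13); 2 and 5 are bought, so there is no separate branch.

Step 6 (key step).
- What may go wrong: over-oxidation of ring A once the C5 oxygen is in place (oxidative loss of the 8-methyl group towards a 5,8-quinone), or single-electron oxidation of ring B by trivalent iodine. The opposite failure is stalled metalation, because ring A is acylated and the chromone is acid-complexed.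
- Fallback: from 10, carbonyl-directed C5–H iodination with a trivalent rhodium catalyst ([Cp*RhCl2]2, AgSbF6, N-iodosuccinimide, pivalic acid, 1,2-dichloroethane, 60 °C) would give 5-iodo-8-methoxy-4-oxo-2-(3,4,5-trimethoxyphenyl)-4H-chromen-7-yl acetate F1. Copper-catalysed Ullmann-type hydroxylation of F1 (CuI, 1,10-phenanthroline, aqueous KOH, DMSO, 80 °C, then dilute HCl, which also recloses any opened chromone) would replace iodine by hydroxyl and cleave the 7-acetate in the same operation. The detour comes back to the route at 13. The C5 oxygen then arrives as hydroxide and no oxidant meets the para-methoxyphenol.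

Step 1.
- What may go wrong: loss of site control in the alkylation, either a second benzylation at O3 or alkylation at O3 in place of O4 when more than one phenoxide is present.
- Fallback: from 1, a Mitsunobu etherification with benzyl alcohol (PPh3, diisopropyl azodicarboxylate, THF, 0 °C) would select by acidity, since only the 4-hydroxyl is acidic enough to protonate the betaine. It comes back at 3 and makes no compound outside the compound list (F0).

Step 3.
- What may go wrong: acylation on oxygen of the hindered phenolate, or a second aroylation of the diketone enolate that would end as a 3-aroylflavone after step 4; incomplete enolisation is the other possibility.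
- Fallback: from 4 and 5, esterification in pyridine with catalytic DMAP would give 6-acetyl-3-(benzyloxy)-2-methoxyphenyl 3,4,5-trimethoxybenzoate F2. KOH in pyridine at 50 °C would then move the aroyl group from oxygen to the methyl carbon (Baker–Venkataraman rearrangement), and the sequence comes back at 7.

Step 5.
- What may go wrong: saturation of the C2–C3 bond in competition with hydrogenolysis, or stalling of the hydrogenolysis through poor solubility of the phenol on the catalyst.
- Fallback: from 8, Lewis-acid debenzylation with BCl3 and pentamethylbenzene as cation scavenger (CH2Cl2, −78 °C) would give 9, isolated this time. Acetylation with Ac2O in pyridine then comes back at 10. No compound outside the compound list is made (F0).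

## Further compounds

F1 | step 6 | 5-iodo-8-methoxy-4-oxo-2-(3,4,5-trimethoxyphenyl)-4H-chromen-7-yl acetate | COc1cc(-c2cc(=O)c3c(I)cc(OC(C)=O)c(OC)c3o2)cc(OC)c1OC
F0 | step 1 | none | none
F2 | step 3 | 6-acetyl-3-(benzyloxy)-2-methoxyphenyl 3,4,5-trimethoxybenzoate | COc1cc(C(=O)Oc2c(C(C)=O)ccc(OCc3ccccc3)c2OC)cc(OC)c1OC
F0 | step 5 | none | none
A1 | alternative 1 | 3,5-bis(benzyloxy)-2-iodo-6-methoxyphenol | COc1c(O)c(I)c(OCc2ccccc2)cc1OCc1ccccc1
A2 | alternative 1 | 5-ethynyl-1,2,3-trimethoxybenzene | COc1cc(C#C)cc(OC)c1OC
A3 | alternative 1 | carbon monoxide | [C-]#[O+]
A4 | alternative 1 | 5,7-bis(benzyloxy)-8-methoxy-2-(3,4,5-trimethoxyphenyl)-4H-chromen-4-one | COc1cc(-c2cc(=O)c3c(OCc4ccccc4)cc(OCc4ccccc4)c(OC)c3o2)cc(OC)c1OC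
A5 | alternative 2 | racemic 4-hydroxy-3-isopropoxy-4-[4-oxo-6-(3,4,5-trimethoxyphenyl)-4H-pyran-2-yl]cyclobut-2-en-1-one | COc1cc(-c2cc(=O)cc(C3(O)C(OC(C)C)=CC3=O)o2)cc(OC)c1OC
A6 | alternative 2 | 5,8-dihydroxy-7-isopropoxy-2-(3,4,5-trimethoxyphenyl)-4H-chromen-4-one | COc1cc(-c2cc(=O)c3c(O)cc(OC(C)C)c(O)c3o2)cc(OC)c1OC
A7 | alternative 3 | 7-(benzyloxy)-5-hydroxy-8-methoxy-4H-chromen-4-one | COc1c(OCc2ccccc2)cc(O)c2c(=O)ccoc12
A8 | alternative 3 | (3,4,5-trimethoxyphenyl)boronic acid | COc1cc(B(O)O)cc(OC)c1OC
A9 | alternative 3 | 7-(benzyloxy)-5-hydroxy-8-methoxy-2-(3,4,5-trimethoxyphenyl)-4H-chromen-4-one | COc1cc(-c2cc(=O)c3c(O)cc(OCc4ccccc4)c(OC)c3o2)cc(OC)c1OC
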